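**Retrosynthetic overview**

1. The plan rests on ring A (C4a, C5, C6, C7, C8, C8a): it is pentasubstituted, carries three adjacent oxygens on C6, C7 and C8, and has a crowded C8a wedged between C8–OMe and stereogenic C1. These six carbons map onto a 2-substituted 3,4-dimethoxyfuran (C8a, C8, C7, C6) and a terminal alkyne (C4a, C5).
2. Key disconnection: C4a–C8a and C5–C6 by intramolecular furan–ynone [4+2] cycloaddition of ynone 20. Ring B closes in the cycloaddition and ring A becomes aromatic when the oxygen bridge opens (furan O becomes C6–OH, the ketone stays at C4), giving tetralone 22.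
3. Ynone 20 comes from Weinreb amide 18 and ethynylmagnesium bromide, and 18 from γ-lactone 16. Both stereocentres are set on one (S)-oxazolidinone: C1 by copper-catalysed addition of the furyl Grignard reagent to cinnamoyl imide 7, C2 by enolate alkylation with methyl bromoacetate.
4. After ring A: methylate C6–OH, debenzylate ring C, cleave the C7 methyl ether para to the C4 ketone with thiolate, and protect as MOM ethers. Then formylate C3, form the enol ether, reduce and transpose with acid to the C3=C4 enal, and deprotect.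
5. Ring order: ring C is purchased; rings B and A are formed together in step 9.

Key step: step 9

Remark: lignan numbering is used (C1 bears ring C, C2 bears C9H2OH, C3 bears the C10 aldehyde). Adding the aryl Grignard reagent to a furyl-acryloyl imide could also set C1, using the auxiliary enantiomer that gives the required configuration; here the furan is made the nucleophile and the aryl group the acceptor substituent, and one auxiliary sets both C1 and C2. Compounds 1 and 8 are taken as purchasable.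

**Route**

Step 1
Reactants: 1 4-(benzyloxy)-3,5-dimethoxybenzaldehyde; 2 malonic acid
Product: 4 (2E)-3-[4-(benzyloxy)-3,5-dimethoxyphenyl]prop-2-enoic acid, via ylidenemalonic acid 3 (not isolated)
Conditions: pyridine, piperidine (10 mol %), 90 °C; aq. HCl work-up
Reagents that add atoms: none
Why: Knoevenagel–Doebner condensation, in which the aldehyde condenses with malonic acid and the ylidenemalonic acid loses CO2 in hot pyridine to give the E acid, with the benzyl ether untouched.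

Step 2
Reactants: 4 (2E)-3-[4-(benzyloxy)-3,5-dimethoxyphenyl]prop-2-enoic acid; 5 (4S)-4-benzyl-1,3-oxazolidin-2-one
Product: 7 (4S)-4-benzyl-3-{(2E)-3-[4-(benzyloxy)-3,5-dimethoxyphenyl]prop-2-enoyl}-1,3-oxazolidin-2-one, via mixed pivalic anhydride 6 (not isolated)
Conditions: t-BuCOCl, Et3N, THF, −20 °C; then LiCl, 5, −20 → 23 °C
Reagents that add atoms: none
Why: N-acylation of the oxazolidinone through the mixed pivalic anhydride, which is attacked at the less hindered cinnamoyl carbonyl under the LiCl/Et3N protocol.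

Step 3
Reactants: 7 (4S)-4-benzyl-3-{(2E)-3-[4-(benzyloxy)-3,5-dimethoxyphenyl]prop-2-enoyl}-1,3-oxazolidin-2-one; 8 3,4-dimethoxyfuran
Product: 11 (4S)-4-benzyl-3-{(3S)-3-[4-(benzyloxy)-3,5-dimethoxyphenyl]-3-(3,4-dimethoxyfuran-2-yl)propanoyl}-1,3-oxazolidin-2-one, via furyllithium 9 (not isolated), via furylmagnesium bromide 10 (not isolated)
Conditions: 8 (2.5 equiv), n-BuLi, THF, −78 → 0 °C; MgBr2·OEt2, 0 °C; CuBr·SMe2 (30 mol %), THF/Me2S, −40 °C; then 7, −40 → −10 °C; aq. NH4Cl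
Reagents that add atoms: none
Why: Copper-catalysed conjugate addition of a heteroaryl Grignard reagent to an N-enoyl oxazolidinone, in which the furan is lithiated at C2, transmetalated to magnesium and delivered to the magnesium-chelated s-cis enoyl unit on the face away from the benzyl group, which sets C1 (3S) in the sense that, with the same auxiliary directing step 4, leads to the trans C1/C2 relationship.

Step 4
Reactants: 11 (4S)-4-benzyl-3-{(3S)-3-[4-(benzyloxy)-3,5-dimethoxyphenyl]-3-(3,4-dimethoxyfuran-2-yl)propanoyl}-1,3-oxazolidin-2-one; 12 methyl bromoacetate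
Product: 14 methyl (3S,4S)-3-{[(4S)-4-benzyl-2-oxo-1,3-oxazolidin-3-yl]carbonyl}-4-[4-(benzyloxy)-3,5-dimethoxyphenyl]-4-(3,4-dimethoxyfuran-2-yl)butanoate, via sodium enolate 13 (not isolated)
Conditions: NaN(SiMe3)2, THF, −78 °C; then 12, −78 → −40 °C; aq. NH4Cl
Reagents that add atoms: none
Why: Auxiliary-controlled (Evans) enolate alkylation, in which the chelated Z enolate takes up the reactive bromoacetate anti to the benzyl group, which sets C2 (3S) and so the relative configuration that becomes trans C1/C2 in ring B.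

Step 5
Reactants: 14 methyl (3S,4S)-3-{[(4S)-4-benzyl-2-oxo-1,3-oxazolidin-3-yl]carbonyl}-4-[4-(benzyloxy)-3,5-dimethoxyphenyl]-4-(3,4-dimethoxyfuran-2-yl)butanoate
Product: 16 (4S)-4-{(S)-[4-(benzyloxy)-3,5-dimethoxyphenyl](3,4-dimethoxyfuran-2-yl)methyl}oxolan-2-one, via hydroxy ester 15 (not isolated)
Conditions: NaBH4, THF/H2O (3:1), 0 → 23 °C; aq. NH4Cl
Reagents that add atoms: none
Why: Chemoselective borohydride reduction of the exocyclic imide carbonyl in wet THF spares the methyl ester and releases the auxiliary, and the primary alkoxide then closes the γ-lactone by 5-exo-trig acyl substitution, so the acid-labile furan never meets acid and no stereocentre is touched.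

Step 6
Reactants: 16 (4S)-4-{(S)-[4-(benzyloxy)-3,5-dimethoxyphenyl](3,4-dimethoxyfuran-2-yl)methyl}oxolan-2-one
Product: 17 (3S,4S)-4-[4-(benzyloxy)-3,5-dimethoxyphenyl]-4-(3,4-dimethoxyfuran-2-yl)-3-(hydroxymethyl)-N-methoxy-N-methylbutanamide
Conditions: MeNHOMe·HCl, i-PrMgCl (premixed, THF, −20 °C); then 16, −20 → 0 °C; aq. NH4Cl
Reagents that add atoms: N,O-dimethylhydroxylamine hydrochloride, CNOC.Cl
Why: Weinreb aminolysis of the lactone by the magnesium amide of N,O-dimethylhydroxylamine, a non-acidic opening that gives the γ-hydroxy Weinreb amide.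

Step 7
Reactants: 17 (3S,4S)-4-[4-(benzyloxy)-3,5-dimethoxyphenyl]-4-(3,4-dimethoxyfuran-2-yl)-3-(hydroxymethyl)-N-methoxy-N-methylbutanamide
Product: 18 (3S,4S)-4-[4-(benzyloxy)-3,5-dimethoxyphenyl]-3-{[(tert-butyldimethylsilyl)oxy]methyl}-4-(3,4-dimethoxyfuran-2-yl)-N-methoxy-N-methylbutanamide
Conditions: TBSCl, imidazole, DMF, 0 → 23 °C
Reagents that add atoms: tert-butyldimethylsilyl chloride, CC(C)(C)[Si](C)(C)Cl
Why: Silylation of the primary alcohol under standard imidazole conditions, done at once so that the hydroxy amide cannot return to the lactone.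

Step 8
Reactants: 18 (3S,4S)-4-[4-(benzyloxy)-3,5-dimethoxyphenyl]-3-{[(tert-butyldimethylsilyl)oxy]methyl}-4-(3,4-dimethoxyfuran-2-yl)-N-methoxy-N-methylbutanamide; 19 ethynylmagnesium bromide
Product: 20 (5S,6S)-6-[4-(benzyloxy)-3,5-dimethoxyphenyl]-5-{[(tert-butyldimethylsilyl)oxy]methyl}-6-(3,4-dimethoxyfuran-2-yl)hex-1-yn-3-one
Conditions: 19 (0.5 M in THF), THF, 0 °C; inverse quench into cold 10% aq. citric acid; used at once
Reagents that add atoms: none
Why: Weinreb ketone synthesis, in which the chelated tetrahedral adduct prevents a second addition and the cold acidic quench protonates the released amine so that it cannot add to the terminal ynone.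

Step 9
Reactants: 20 (5S,6S)-6-[4-(benzyloxy)-3,5-dimethoxyphenyl]-5-{[(tert-butyldimethylsilyl)oxy]methyl}-6-(3,4-dimethoxyfuran-2-yl)hex-1-yn-3-one
Product: 22 (3S,4S)-4-[4-(benzyloxy)-3,5-dimethoxyphenyl]-3-{[(tert-butyldimethylsilyl)oxy]methyl}-7-hydroxy-5,6-dimethoxy-3,4-dihydronaphthalen-1(2H)-one, via oxa-bridged cycloadduct 21 (not isolated)
Conditions: PhMe (0.01 M), 2,6-di-tert-butyl-4-methylphenol (10 mol %), 80 °C, argon; then PPTS (10 mol %), 23 °C
Reagents that add atoms: none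
Why: Thermal intramolecular Diels–Alder reaction of the furan (diene C8a, C8, C7, C6) with the tethered ynone (dienophile C4a, C5), a normal-demand [4+2] cycloaddition in which the two methoxy groups raise the diene HOMO and the ketone lowers the alkyne LUMO, forms C4a–C8a and C5–C6 and gives oxanorbornadiene 21. The closest known reaction type is the intramolecular furan–alkynone Diels–Alder benzannulation that gives hydroxy-tetralones after opening of the oxygen bridge. Ring B closes as a six-membered carbocycle in the fused mode set by the four-atom tether C1–C2–C3–C4, with the ketone inside the new ring; ring A closes as the six-membered ring of the cycloadduct and becomes benzenoid when the C8a–O bond ionises, helped by the C7 methoxy group through C8=C7, and the C6 proton is lost. No lasting stereocentre is made: the two bridgehead centres of 21 are erased on aromatisation, and C1 and C2 take no part and keep their configuration. Only regiocontrol is needed and the tether supplies it, because the alkyne can span the furan 2,5-positions in one orientation only and because only cleavage at C8a–O leaves a hydrogen (on C6) to be lost, so the phenol appears at C6 and the ketone at C4. High dilution and a radical inhibitor protect the terminal ynone from intermolecular addition, and the trace of PPTS opens any bridge that survives the heating.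

Step 10
Reactants: 22 (3S,4S)-4-[4-(benzyloxy)-3,5-dimethoxyphenyl]-3-{[(tert-butyldimethylsilyl)oxy]methyl}-7-hydroxy-5,6-dimethoxy-3,4-dihydronaphthalen-1(2H)-one
Product: 23 (3S,4S)-4-[4-(benzyloxy)-3,5-dimethoxyphenyl]-3-{[(tert-butyldimethylsilyl)oxy]methyl}-5,6,7-trimethoxy-3,4-dihydronaphthalen-1(2H)-one
Conditions: MeI, K2CO3, acetone, 45 °C
Reagents that add atoms: iodomethane, CI
Why: Williamson O-methylation of the only free phenol (C6–OH), with a base too weak to enolise the aryl ketone.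

Step 11
Reactants: 23 (3S,4S)-4-[4-(benzyloxy)-3,5-dimethoxyphenyl]-3-{[(tert-butyldimethylsilyl)oxy]methyl}-5,6,7-trimethoxy-3,4-dihydronaphthalen-1(2H)-one
Product: 24 (3S,4S)-3-{[(tert-butyldimethylsilyl)oxy]methyl}-4-(4-hydroxy-3,5-dimethoxyphenyl)-5,6,7-trimethoxy-3,4-dihydronaphthalen-1(2H)-one
Conditions: H2 (1 atm), 10% Pd/C, EtOAc, 23 °C
Reagents that add atoms: none
Why: Hydrogenolysis of the benzyl aryl ether, which is clean here because no alkene is present and the aryl ketone and the silyl ether are inert under these mild conditions.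

Step 12
Reactants: 24 (3S,4S)-3-{[(tert-butyldimethylsilyl)oxy]methyl}-4-(4-hydroxy-3,5-dimethoxyphenyl)-5,6,7-trimethoxy-3,4-dihydronaphthalen-1(2H)-one
Product: 25 (3S,4S)-3-{[(tert-butyldimethylsilyl)oxy]methyl}-6-hydroxy-4-(4-hydroxy-3,5-dimethoxyphenyl)-5,7-dimethoxy-3,4-dihydronaphthalen-1(2H)-one
Conditions: NaSEt, DMF, 100 °C, argon; then cold dilute aq. HCl to pH 4
Reagents that add atoms: none
Why: Nucleophilic (SN2) demethylation by thiolate, selective for the C7 methyl ether because it alone releases a phenoxide para to the C4 ketone, while ring C is already a phenoxide and each ring stops reacting once it carries one.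

Step 13
Reactants: 25 (3S,4S)-3-{[(tert-butyldimethylsilyl)oxy]methyl}-6-hydroxy-4-(4-hydroxy-3,5-dimethoxyphenyl)-5,7-dimethoxy-3,4-dihydronaphthalen-1(2H)-one
Product: 26 (3S,4S)-3-{[(tert-butyldimethylsilyl)oxy]methyl}-5,7-dimethoxy-6-(methoxymethoxy)-4-[3,5-dimethoxy-4-(methoxymethoxy)phenyl]-3,4-dihydronaphthalen-1(2H)-one
Conditions: MOMCl, i-Pr2NEt, n-Bu4NI (10 mol %), CH2Cl2, 0 → 40 °C
Reagents that add atoms: chloromethyl methyl ether, COCCl
Why: O-alkylation of both phenols to base-stable MOM acetals with an amine base that does not enolise the ketone.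

Step 14
Reactants: 26 (3S,4S)-3-{[(tert-butyldimethylsilyl)oxy]methyl}-5,7-dimethoxy-6-(methoxymethoxy)-4-[3,5-dimethoxy-4-(methoxymethoxy)phenyl]-3,4-dihydronaphthalen-1(2H)-one; 27 ethyl formate
Product: 28 (2Z,3R,4S)-3-{[(tert-butyldimethylsilyl)oxy]methyl}-2-(hydroxymethylidene)-5,7-dimethoxy-6-(methoxymethoxy)-4-[3,5-dimethoxy-4-(methoxymethoxy)phenyl]-3,4-dihydronaphthalen-1(2H)-one
Conditions: 27, NaH, EtOH (cat.), THF, 0 → 23 °C; AcOH quench
Reagents that add atoms: none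
Why: Crossed Claisen formylation at C3, the only enolisable position, which is driven by formation of the chelated enolate of the β-keto aldehyde and leaves C2 untouched because its hydrogen is not acidified.

Step 15
Reactants: 28 (2Z,3R,4S)-3-{[(tert-butyldimethylsilyl)oxy]methyl}-2-(hydroxymethylidene)-5,7-dimethoxy-6-(methoxymethoxy)-4-[3,5-dimethoxy-4-(methoxymethoxy)phenyl]-3,4-dihydronaphthalen-1(2H)-one
Product: 29 (2E,3R,4S)-3-{[(tert-butyldimethylsilyl)oxy]methyl}-5,7-dimethoxy-6-(methoxymethoxy)-4-[3,5-dimethoxy-4-(methoxymethoxy)phenyl]-2-[(propan-2-yloxy)methylidene]-3,4-dihydronaphthalen-1(2H)-one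
Conditions: i-PrI, K2CO3, acetone, 50 °C
Reagents that add atoms: 2-iodopropane, CC(C)I
Why: O-alkylation of the hydroxymethylene ketone enolate, favoured over C-alkylation with a secondary iodide and carbonate, gives the vinylogous ester, and either alkene geometry serves in the next step.

Step 16
Reactants: 29 (2E,3R,4S)-3-{[(tert-butyldimethylsilyl)oxy]methyl}-5,7-dimethoxy-6-(methoxymethoxy)-4-[3,5-dimethoxy-4-(methoxymethoxy)phenyl]-2-[(propan-2-yloxy)methylidene]-3,4-dihydronaphthalen-1(2H)-one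
Product: 31 (3R,4S)-3-{[(tert-butyldimethylsilyl)oxy]methyl}-5,7-dimethoxy-6-(methoxymethoxy)-4-[3,5-dimethoxy-4-(methoxymethoxy)phenyl]-3,4-dihydronaphthalene-2-carbaldehyde, via allylic alcohol 30 (not isolated)
Conditions: i-Bu2AlH, CH2Cl2, −78 °C; then 1 M aq. HCl, THF, 0 °C
Reagents that add atoms: water, O
Why: 1,2-Hydride reduction of the vinylogous ester followed by acid-induced allylic transposition and enol ether hydrolysis (the classical alkoxymethylene ketone to enal conversion) moves the carbonyl to C10 and places the alkene at C3=C4, with C2 never enolised.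

Step 17
Reactants: 31 (3R,4S)-3-{[(tert-butyldimethylsilyl)oxy]methyl}-5,7-dimethoxy-6-(methoxymethoxy)-4-[3,5-dimethoxy-4-(methoxymethoxy)phenyl]-3,4-dihydronaphthalene-2-carbaldehyde
Product: 32 (3R,4S)-6-hydroxy-4-(4-hydroxy-3,5-dimethoxyphenyl)-3-(hydroxymethyl)-5,7-dimethoxy-3,4-dihydronaphthalene-2-carbaldehyde, the target, (1S,2R) in lignan numbering
Conditions: 3 M aq. HCl, THF, 40 °C, argon
Reagents that add atoms: none
Why: Acid hydrolysis of the two aryl MOM acetals and the primary silyl ether in one operation, under aqueous conditions that a p-hydroxycinnamaldehyde-type enal should tolerate.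

**Compound list**

1 | 4-(benzyloxy)-3,5-dimethoxybenzaldehyde | COc1cc(C=O)cc(OC)c1OCc1ccccc1 | starting material
2 | malonic acid | OC(=O)CC(=O)O | starting material
3 | 2-{[4-(benzyloxy)-3,5-dimethoxyphenyl]methylidene}propanedioic acid | COc1cc(C=C(C(=O)O)C(=O)O)cc(OC)c1OCc1ccccc1 | intermediate
4 | (2E)-3-[4-(benzyloxy)-3,5-dimethoxyphenyl]prop-2-enoic acid | COc1cc(/C=C/C(=O)O)cc(OC)c1OCc1ccccc1 | intermediate
5 | (4S)-4-benzyl-1,3-oxazolidin-2-one | O=C1N[C@@H](Cc2ccccc2)CO1 | starting material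
6 | (2E)-3-[4-(benzyloxy)-3,5-dimethoxyphenyl]prop-2-enoic 2,2-dimethylpropanoic anhydride | COc1cc(/C=C/C(=O)OC(=O)C(C)(C)C)cc(OC)c1OCc1ccccc1 | intermediate
7 | (4S)-4-benzyl-3-{(2E)-3-[4-(benzyloxy)-3,5-dimethoxyphenyl]prop-2-enoyl}-1,3-oxazolidin-2-one | COc1cc(/C=C/C(=O)N2[C@@H](Cc3ccccc3)COC2=O)cc(OC)c1OCc1ccccc1 | intermediate
8 | 3,4-dimethoxyfuran | COc1cocc1OC | starting material
9 | (3,4-dimethoxyfuran-2-yl)lithium | [Li]c1occ(OC)c1OC | intermediate
10 | bromo(3,4-dimethoxyfuran-2-yl)magnesium | Br[Mg]c1occ(OC)c1OC | intermediate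
11 | (4S)-4-benzyl-3-{(3S)-3-[4-(benzyloxy)-3,5-dimethoxyphenyl]-3-(3,4-dimethoxyfuran-2-yl)propanoyl}-1,3-oxazolidin-2-one | COc1cc([C@@H](c2occ(OC)c2OC)CC(=O)N3[C@@H](Cc4ccccc4)COC3=O)cc(OC)c1OCc1ccccc1 | intermediate
12 | methyl bromoacetate | COC(=O)CBr | starting material
13 | sodium (1Z,3S)-1-[(4S)-4-benzyl-2-oxo-1,3-oxazolidin-3-yl]-3-[4-(benzyloxy)-3,5-dimethoxyphenyl]-3-(3,4-dimethoxyfuran-2-yl)prop-1-en-1-olate | COc1cc([C@@H](c2occ(OC)c2OC)/C=C(\[O-])N3[C@@H](Cc4ccccc4)COC3=O)cc(OC)c1OCc1ccccc1.[Na+] | intermediate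
14 | methyl (3S,4S)-3-{[(4S)-4-benzyl-2-oxo-1,3-oxazolidin-3-yl]carbonyl}-4-[4-(benzyloxy)-3,5-dimethoxyphenyl]-4-(3,4-dimethoxyfuran-2-yl)butanoate | COc1cc([C@@H](c2occ(OC)c2OC)[C@H](CC(=O)OC)C(=O)N3[C@@H](Cc4ccccc4)COC3=O)cc(OC)c1OCc1ccccc1 | intermediate
15 | methyl (3S,4S)-4-[4-(benzyloxy)-3,5-dimethoxyphenyl]-4-(3,4-dimethoxyfuran-2-yl)-3-(hydroxymethyl)butanoate | COc1cc([C@@H](c2occ(OC)c2OC)[C@H](CC(=O)OC)CO)cc(OC)c1OCc1ccccc1 | intermediate
16 | (4S)-4-{(S)-[4-(benzyloxy)-3,5-dimethoxyphenyl](3,4-dimethoxyfuran-2-yl)methyl}oxolan-2-one | COc1cc([C@@H](c2occ(OC)c2OC)[C@@H]3CC(=O)OC3)cc(OC)c1OCc1ccccc1 | intermediate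
17 | (3S,4S)-4-[4-(benzyloxy)-3,5-dimethoxyphenyl]-4-(3,4-dimethoxyfuran-2-yl)-3-(hydroxymethyl)-N-methoxy-N-methylbutanamide | COc1cc([C@@H](c2occ(OC)c2OC)[C@@H](CO)CC(=O)N(C)OC)cc(OC)c1OCc1ccccc1 | intermediate
18 | (3S,4S)-4-[4-(benzyloxy)-3,5-dimethoxyphenyl]-3-{[(tert-butyldimethylsilyl)oxy]methyl}-4-(3,4-dimethoxyfuran-2-yl)-N-methoxy-N-methylbutanamide | COc1cc([C@@H](c2occ(OC)c2OC)[C@@H](CO[Si](C)(C)C(C)(C)C)CC(=O)N(C)OC)cc(OC)c1OCc1ccccc1 | intermediate
19 | ethynylmagnesium bromide | C#C[Mg]Br | starting material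
20 | (5S,6S)-6-[4-(benzyloxy)-3,5-dimethoxyphenyl]-5-{[(tert-butyldimethylsilyl)oxy]methyl}-6-(3,4-dimethoxyfuran-2-yl)hex-1-yn-3-one | COc1cc([C@@H](c2occ(OC)c2OC)[C@@H](CO[Si](C)(C)C(C)(C)C)CC(=O)C#C)cc(OC)c1OCc1ccccc1 | intermediate
21 | (3S,4S)-4-[4-(benzyloxy)-3,5-dimethoxyphenyl]-3-{[(tert-butyldimethylsilyl)oxy]methyl}-5,6-dimethoxy-3,4-dihydro-2H-4a,7-epoxynaphthalen-1(7H)-one (oxygen bridge drawn syn to the C4 aryl group; either bridgehead diastereomer converges) | O=C1C[C@H](CO[Si](C)(C)C(C)(C)C)[C@@H](c2cc(OC)c(OCc3ccccc3)c(OC)c2)[C@@]45O[C@@H](C=C14)C(OC)=C5OC | intermediate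
22 | (3S,4S)-4-[4-(benzyloxy)-3,5-dimethoxyphenyl]-3-{[(tert-butyldimethylsilyl)oxy]methyl}-7-hydroxy-5,6-dimethoxy-3,4-dihydronaphthalen-1(2H)-one | COc1cc([C@H]2c3c(cc(O)c(OC)c3OC)C(=O)C[C@@H]2CO[Si](C)(C)C(C)(C)C)cc(OC)c1OCc1ccccc1 | intermediate
23 | (3S,4S)-4-[4-(benzyloxy)-3,5-dimethoxyphenyl]-3-{[(tert-butyldimethylsilyl)oxy]methyl}-5,6,7-trimethoxy-3,4-dihydronaphthalen-1(2H)-one | COc1cc([C@H]2c3c(cc(OC)c(OC)c3OC)C(=O)C[C@@H]2CO[Si](C)(C)C(C)(C)C)cc(OC)c1OCc1ccccc1 | intermediate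
24 | (3S,4S)-3-{[(tert-butyldimethylsilyl)oxy]methyl}-4-(4-hydroxy-3,5-dimethoxyphenyl)-5,6,7-trimethoxy-3,4-dihydronaphthalen-1(2H)-one | COc1cc([C@H]2c3c(cc(OC)c(OC)c3OC)C(=O)C[C@@H]2CO[Si](C)(C)C(C)(C)C)cc(OC)c1O | intermediate
25 | (3S,4S)-3-{[(tert-butyldimethylsilyl)oxy]methyl}-6-hydroxy-4-(4-hydroxy-3,5-dimethoxyphenyl)-5,7-dimethoxy-3,4-dihydronaphthalen-1(2H)-one | COc1cc([C@H]2c3c(cc(OC)c(O)c3OC)C(=O)C[C@@H]2CO[Si](C)(C)C(C)(C)C)cc(OC)c1O | intermediate
26 | (3S,4S)-3-{[(tert-butyldimethylsilyl)oxy]methyl}-5,7-dimethoxy-6-(methoxymethoxy)-4-[3,5-dimethoxy-4-(methoxymethoxy)phenyl]-3,4-dihydronaphthalen-1(2H)-one | COc1cc([C@H]2c3c(cc(OC)c(OCOC)c3OC)C(=O)C[C@@H]2CO[Si](C)(C)C(C)(C)C)cc(OC)c1OCOC | intermediate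
27 | ethyl formate | CCOC=O | starting material
28 | (2Z,3R,4S)-3-{[(tert-butyldimethylsilyl)oxy]methyl}-2-(hydroxymethylidene)-5,7-dimethoxy-6-(methoxymethoxy)-4-[3,5-dimethoxy-4-(methoxymethoxy)phenyl]-3,4-dihydronaphthalen-1(2H)-one | COc1cc([C@H]2c3c(cc(OC)c(OCOC)c3OC)C(=O)/C(=C\O)[C@@H]2CO[Si](C)(C)C(C)(C)C)cc(OC)c1OCOC | intermediate
29 | (2E,3R,4S)-3-{[(tert-butyldimethylsilyl)oxy]methyl}-5,7-dimethoxy-6-(methoxymethoxy)-4-[3,5-dimethoxy-4-(methoxymethoxy)phenyl]-2-[(propan-2-yloxy)methylidene]-3,4-dihydronaphthalen-1(2H)-one | COc1cc([C@H]2c3c(cc(OC)c(OCOC)c3OC)C(=O)/C(=C/OC(C)C)[C@@H]2CO[Si](C)(C)C(C)(C)C)cc(OC)c1OCOC | intermediate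
30 | (2E,3R,4S)-3-{[(tert-butyldimethylsilyl)oxy]methyl}-5,7-dimethoxy-6-(methoxymethoxy)-4-[3,5-dimethoxy-4-(methoxymethoxy)phenyl]-2-[(propan-2-yloxy)methylidene]-1,2,3,4-tetrahydronaphthalen-1-ol (both C1 carbinol epimers) | COc1cc([C@H]2c3c(cc(OC)c(OCOC)c3OC)C(O)/C(=C/OC(C)C)[C@@H]2CO[Si](C)(C)C(C)(C)C)cc(OC)c1OCOC | intermediate
31 | (3R,4S)-3-{[(tert-butyldimethylsilyl)oxy]methyl}-5,7-dimethoxy-6-(methoxymethoxy)-4-[3,5-dimethoxy-4-(methoxymethoxy)phenyl]-3,4-dihydronaphthalene-2-carbaldehyde | COc1cc([C@H]2c3c(cc(OC)c(OCOC)c3OC)C=C(C=O)[C@@H]2CO[Si](C)(C)C(C)(C)C)cc(OC)c1OCOC | intermediate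
32 | (3R,4S)-6-hydroxy-4-(4-hydroxy-3,5-dimethoxyphenyl)-3-(hydroxymethyl)-5,7-dimethoxy-3,4-dihydronaphthalene-2-carbaldehyde | COc1cc([C@H]2c3c(cc(OC)c(O)c3OC)C=C(C=O)[C@@H]2CO)cc(OC)c1O | target

**Step count and risks**

Total step count: 17. Longest linear sequence: 17 steps (1 to 32).

Steps most likely to fail:

Step 9 (key step). The terminal ynone may be consumed by intermolecular conjugate addition or oligomerisation before it cycloadds, or the bridged adduct may ionise at C6–O and rearrange instead of aromatising. The fallback sets out from 18 and comes back at 22, and changes the dienophile to a silicon-capped one that can be purified and stored. LiC≡CSiMe3 (THF, −78 °C) should convert 18 into (5S,6S)-6-[4-(benzyloxy)-3,5-dimethoxyphenyl]-5-{[(tert-butyldimethylsilyl)oxy]methyl}-6-(3,4-dimethoxyfuran-2-yl)-1-(trimethylsilyl)hex-1-yn-3-one F1. Heating (PhMe, 110 °C) should take it through the silylated oxa-bridged cycloadduct F2 to the C5-silylated phenol (3S,4S)-4-[4-(benzyloxy)-3,5-dimethoxyphenyl]-3-{[(tert-butyldimethylsilyl)oxy]methyl}-7-hydroxy-5,6-dimethoxy-8-(trimethylsilyl)-3,4-dihydronaphthalen-1(2H)-one F3. Ipso-protodesilylation ortho to the phenol (CF3CO2H, CH2Cl2, 0 °C) then returns 22.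

Step 3. Transfer of the 2-furyl group from copper may be slow, so that imide 7 is recovered or the Grignard reagent attacks the imide carbonyl groups, and facial selectivity may erode. The fallback sets out from 8 and comes back at 11; it exchanges the roles of the two aryl partners on whichever auxiliary enantiomer is found in a two-run screen to give the 3S adduct and then exchanges the auxiliary if needed, using only aryl-copper additions of the standard kind.
- Furyllithium 9 is formylated with DMF to 3,4-dimethoxyfuran-2-carbaldehyde F4.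
- Knoevenagel–Doebner condensation with 2 gives, through 2-[(3,4-dimethoxyfuran-2-yl)methylidene]propanedioic acid F5, (2E)-3-(3,4-dimethoxyfuran-2-yl)prop-2-enoic acid F6.
- Its mixed pivalic anhydride F7 (t-BuCOCl, Et3N) acylates the chosen enantiomer of 4-benzyl-1,3-oxazolidin-2-one (LiCl) to give 4-benzyl-3-[(2E)-3-(3,4-dimethoxyfuran-2-yl)prop-2-enoyl]-1,3-oxazolidin-2-one F8.
- 4-Bromo-2,6-dimethoxyphenol is benzylated (BnBr, K2CO3) to 2-(benzyloxy)-5-bromo-1,3-dimethoxybenzene F9 and converted with Mg into [4-(benzyloxy)-3,5-dimethoxyphenyl]magnesium bromide F10.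
- F10 adds to F8 under CuBr·SMe2 to give 4-benzyl-3-{(3S)-3-[4-(benzyloxy)-3,5-dimethoxyphenyl]-3-(3,4-dimethoxyfuran-2-yl)propanoyl}-1,3-oxazolidin-2-one F11.
- Unless F11 is already 11, LiOH/H2O2 releases (3S)-3-[4-(benzyloxy)-3,5-dimethoxyphenyl]-3-(3,4-dimethoxyfuran-2-yl)propanoic acid F12, and its mixed pivalic anhydride F13 acylates 5 (LiCl, Et3N) to give 11.

Step 12. The thiolate may attack a methyl group other than the one on the C7 oxygen, or conversion may stall while the silyl ether is lost at 100 °C. The fallback sets out from 23 and comes back at 25, replacing steps 11 and 12 by a Lewis-acid cleavage that relies on chelation instead of SN2 selectivity. AlCl3 (excess, CH2Cl2, 0 → 23 °C) should cleave the two ethers whose oxygen is flanked by two methoxy groups, namely the ring C benzyl ether and the C7 methyl ether para to the ketone, together with the silyl ether. This gives (3S,4S)-6-hydroxy-3-(hydroxymethyl)-4-(4-hydroxy-3,5-dimethoxyphenyl)-5,7-dimethoxy-3,4-dihydronaphthalen-1(2H)-one F14. TBSCl/imidazole silylates all three hydroxyl groups to the tris(silyl) ether F15, and K2CO3 in MeOH at 0 °C removes the two aryl silyl ethers selectively to give 25.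

Further compounds
F1 | step 9 | (5S,6S)-6-[4-(benzyloxy)-3,5-dimethoxyphenyl]-5-{[(tert-butyldimethylsilyl)oxy]methyl}-6-(3,4-dimethoxyfuran-2-yl)-1-(trimethylsilyl)hex-1-yn-3-one | COc1cc([C@@H](c2occ(OC)c2OC)[C@@H](CO[Si](C)(C)C(C)(C)C)CC(=O)C#C[Si](C)(C)C)cc(OC)c1OCc1ccccc1
F2 | step 9 | (3S,4S)-4-[4-(benzyloxy)-3,5-dimethoxyphenyl]-3-{[(tert-butyldimethylsilyl)oxy]methyl}-5,6-dimethoxy-8-(trimethylsilyl)-3,4-dihydro-2H-4a,7-epoxynaphthalen-1(7H)-one | O=C1C[C@H](CO[Si](C)(C)C(C)(C)C)[C@@H](c2cc(OC)c(OCc3ccccc3)c(OC)c2)[C@@]45O[C@@H](C([Si](C)(C)C)=C14)C(OC)=C5OC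
F3 | step 9 | (3S,4S)-4-[4-(benzyloxy)-3,5-dimethoxyphenyl]-3-{[(tert-butyldimethylsilyl)oxy]methyl}-7-hydroxy-5,6-dimethoxy-8-(trimethylsilyl)-3,4-dihydronaphthalen-1(2H)-one | COc1cc([C@H]2c3c(c([Si](C)(C)C)c(O)c(OC)c3OC)C(=O)C[C@@H]2CO[Si](C)(C)C(C)(C)C)cc(OC)c1OCc1ccccc1
F4 | step 3 | 3,4-dimethoxyfuran-2-carbaldehyde | COc1coc(C=O)c1OC
F5 | step 3 | 2-[(3,4-dimethoxyfuran-2-yl)methylidene]propanedioic acid | COc1coc(C=C(C(=O)O)C(=O)O)c1OC
F6 | step 3 | (2E)-3-(3,4-dimethoxyfuran-2-yl)prop-2-enoic acid | COc1coc(/C=C/C(=O)O)c1OC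
F7 | step 3 | (2E)-3-(3,4-dimethoxyfuran-2-yl)prop-2-enoic 2,2-dimethylpropanoic anhydride | COc1coc(/C=C/C(=O)OC(=O)C(C)(C)C)c1OC
F8 | step 3 | 4-benzyl-3-[(2E)-3-(3,4-dimethoxyfuran-2-yl)prop-2-enoyl]-1,3-oxazolidin-2-one (one enantiomer; the auxiliary is written and drawn without its configuration here and in F11) | COc1coc(/C=C/C(=O)N2C(Cc3ccccc3)COC2=O)c1OC
F9 | step 3 | 2-(benzyloxy)-5-bromo-1,3-dimethoxybenzene | COc1cc(Br)cc(OC)c1OCc1ccccc1
F10 | step 3 | [4-(benzyloxy)-3,5-dimethoxyphenyl]magnesium bromide | COc1cc([Mg]Br)cc(OC)c1OCc1ccccc1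
F11 | step 3 | 4-benzyl-3-{(3S)-3-[4-(benzyloxy)-3,5-dimethoxyphenyl]-3-(3,4-dimethoxyfuran-2-yl)propanoyl}-1,3-oxazolidin-2-one | COc1cc([C@@H](c2occ(OC)c2OC)CC(=O)N3C(Cc4ccccc4)COC3=O)cc(OC)c1OCc1ccccc1
F12 | step 3 | (3S)-3-[4-(benzyloxy)-3,5-dimethoxyphenyl]-3-(3,4-dimethoxyfuran-2-yl)propanoic acid | COc1cc([C@@H](c2occ(OC)c2OC)CC(=O)O)cc(OC)c1OCc1ccccc1
F13 | step 3 | (3S)-3-[4-(benzyloxy)-3,5-dimethoxyphenyl]-3-(3,4-dimethoxyfuran-2-yl)propanoic 2,2-dimethylpropanoic anhydride | COc1cc([C@@H](c2occ(OC)c2OC)CC(=O)OC(=O)C(C)(C)C)cc(OC)c1OCc1ccccc1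
F14 | step 12 | (3S,4S)-6-hydroxy-3-(hydroxymethyl)-4-(4-hydroxy-3,5-dimethoxyphenyl)-5,7-dimethoxy-3,4-dihydronaphthalen-1(2H)-one | COc1cc([C@H]2c3c(cc(OC)c(O)c3OC)C(=O)C[C@@H]2CO)cc(OC)c1O
F15 | step 12 | (3S,4S)-6-[(tert-butyldimethylsilyl)oxy]-3-{[(tert-butyldimethylsilyl)oxy]methyl}-4-{4-[(tert-butyldimethylsilyl)oxy]-3,5-dimethoxyphenyl}-5,7-dimethoxy-3,4-dihydronaphthalen-1(2H)-one | COc1cc([C@H]2c3c(cc(OC)c(O[Si](C)(C)C(C)(C)C)c3OC)C(=O)C[C@@H]2CO[Si](C)(C)C(C)(C)C)cc(OC)c1O[Si](C)(C)C(C)(C)C
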